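**Retrosynthetic overview**

1. Target 36 ⇒ (E)-alkenyltrifluoroborate 34 (enol ester C8–O bond by copper-catalysed acyloxylation) ⇒ keto aldehyde 31 ⇒ enone 23. The C5 and C10 side chains are put on the finished core (α-iodination/Stille coupling, conjugate vinyl addition, kinetic protonation, ozonolysis).
2. 23 ⇒ tricyclic hydroxy ketone 22 ⇒ keto lactone 16. Two temporary carbonyl oxygens (the C1 ketone on the one-carbon bridge and the C18 lactone carbonyl) are removed after use.
3. 16 ⇒ monocyclic vicinal tricarbonyl 14. One cascade forms C2–C3 (aldol) and O15–C18 (lactonisation) and so closes the seven-membered carbocycle and the pyran ring onto the preformed cyclohexane ring A.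
4. Enabling feature: C3 is a tertiary carbinol carbon flanked by the C4 ketone and by C18 (the OCH2 carbon of the pyran), i.e. the adduct carbon of the central carbonyl of a 1,2,3-tricarbonyl chain. C3 is β to C1 (the one-carbon bridge of the bicyclo[4.3.1]decane, held as a ketone so that the ring-fusion carbon C2 is an enolate carbon), and the tertiary alcohol oxygen O15 on C15 sits δ to C18.
5. 14 ⇒ (S)-carvone 1 (supplies C14) by chiral-imine Michael addition (quaternary C11), Mukaiyama hydration (C15–OH) and acyl ylide homologation (C3, C18). Ring order: ring A from the chiral pool, then the seven-membered ring and the pyran ring together in step 8.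

Key step: step 8

Remark on locants: C1 = CH2 bridge between C2 and C11; C2 = ring-fusion CH; C3 = carbinol carbon; C4 = ring ketone; C5 = CH carrying the acetonyl chain (C6, C7, C19); C8=C9 = enol ester alkene (C9 on C10); C11 = quaternary carbon with methyl C20; C12, C13 = ring A methylenes; C14 = ring A CH; C15 = CMe2 carrying ring oxygen O15; C18 = OCH2.

Remark on the chemistry: tricarbonyl 14 is assumed to be handled as its C3 hydrate, which loses water under the conditions of step 8; it is drawn anhydrous. Compounds 18, 20 and 21 are carried as epimer mixtures at C1 (18 also at C18); these centres end as methylene groups.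

**Route**

Step 1
Reactants: 1 (S)-(+)-carvone
Product: 3 (2RS,5S)-dihydrocarvone, via lithium enolate 2 (not isolated)
Conditions: LiBH(s-Bu)3, THF, −78 °C; then 1 M HCl, 0 °C
Reagents that add atoms: none
Why: Conjugate (1,4) hydride reduction of the β-unsubstituted enone leaves the isopropenyl group and the C14 centre untouched, and the configuration of the new methyl-bearing carbon is irrelevant because it is erased in steps 2 and 3.

Step 2
Reactants: 3 (2RS,5S)-dihydrocarvone; 4 (S)-1-phenylethylamine
Product: 5 N-[(1S)-1-phenylethyl] ketimine of 3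
Conditions: p-TsOH (cat.), toluene, reflux (Dean–Stark)
Reagents that add atoms: 4 (S)-1-phenylethylamine, C[C@H](N)c1ccccc1
Why: Acid-catalysed ketimine condensation driven by azeotropic removal of water; no lasting stereocentre is created.

Step 3
Reactants: 5 ketimine; 6 methyl acrylate
Product: 8 keto ester with quaternary C11, via Michael adduct imine 7 (not isolated)
Conditions: neat 6, hydroquinone (cat.), 40 °C; then 20% aq. AcOH, THF, 25 °C
Reagents that add atoms: 6 methyl acrylate, C=CC(=O)OC; water, O
Why: Asymmetric Michael addition of the chiral imine through its more substituted secondary enamine tautomer (aza-ene-like transition state) makes C11 quaternary with the new chain trans to the isopropenyl group (1R) under control of the (S)-phenylethyl group, both C2 epimers of 3 converging on one product, and mild acid then hydrolyses the imine.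

Step 4
Reactants: 8 keto ester
Product: 9 tertiary alcohol (C15–OH)
Conditions: Co(acac)2 (cat.), PhSiH3, O2 (1 atm), THF, 25 °C
Reagents that add atoms: dioxygen, O=O
Why: Mukaiyama hydration (hydrogen-atom transfer from a cobalt hydride, O2 capture, reduction) adds water in the Markovnikov sense to the 1,1-disubstituted alkene only and forms no new stereocentre.

Step 5
Reactants: 9 hydroxy keto ester
Product: 11 hydroxy keto acid, via lithium carboxylate 10 (not isolated)
Conditions: LiOH, THF/H2O, 25 °C; then 1 M HCl
Reagents that add atoms: lithium hydroxide, [Li+].[OH-]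
Why: Ester saponification; the α-quaternary ketone carries no epimerisable stereocentre.

Step 6
Reactants: 11 hydroxy keto acid; 12 methyl (triphenylphosphoranylidene)acetate
Product: 13 keto ylide
Conditions: DCC, DMAP (cat.), CH2Cl2, 0 → 25 °C
Reagents that add atoms: 12 methyl (triphenylphosphoranylidene)acetate, COC(=O)C=P(c1ccccc1)(c1ccccc1)c1ccccc1
Why: Carbodiimide-mediated C-acylation of a stabilised phosphorus ylide installs C3 and C18, while the hindered tertiary hydroxyl is not acylated.

Step 7
Reactants: 13 keto ylide
Product: 14 vicinal tricarbonyl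
Conditions: dimethyldioxirane (2.2 equiv), acetone/CH2Cl2, −40 → 0 °C
Reagents that add atoms: dimethyldioxirane, CC1(C)OO1
Why: Oxidative cleavage of the ylide C=P bond (acyl ylide route to vicinal tricarbonyl compounds) unveils the central C3 carbonyl under neutral conditions.

Step 8
Reactants: 14 vicinal tricarbonyl
Product: 16 tricyclic keto lactone, via aldol adduct 15 (not isolated)
Conditions: MgBr2·OEt2, i-Pr2NEt, 4 Å molecular sieves, CH2Cl2, 0 → 40 °C
Reagents that add atoms: none
Why: Soft enolisation of the C1 ketone, possible only toward C2 because C11 is quaternary, gives a magnesium enolate that adds in a 7-(enolendo)-exo-trig aldol to C3, the central and most electrophilic carbonyl of the tricarbonyl chain, and the tertiary C15 hydroxyl then attacks the neighbouring ester carbon C18 in a 6-exo-trig lactonisation with loss of methanol. The closest known reaction types are the aldol addition of enolisable ketones to vicinal tricarbonyl compounds and the lactonisation of δ-hydroxy esters. C2 is fixed by the tether, because the chain hangs from C11 and can reach C2 only on the face of ring A that carries C10 (1,3-cis bridging), which is trans to the C15 substituent set by carvone. C3 is selected under thermodynamic control, because the aldol is reversible and only the epimer with C18 syn to C14 can lactonise. The C3 epimer and the regioisomeric adduct at C4 should return by retro-aldol (or α-ketol shift) and be funnelled into 16. The selectivities needed are C2-only enolisation, attack at C3 rather than C4 and lactonisation rather than hemiketal formation; they rest on the quaternary C11, on the higher electrophilicity of the central carbonyl combined with reversibility, and on the uptake of methanol by the sieves.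

Step 9
Reactants: 16 tricyclic keto lactone
Product: 18 bis-silylated lactol alcohol, via bis-silyl keto lactone 17 (not isolated)
Conditions: Me3SiOTf (2.3 equiv), Et3N, CH2Cl2, 0 °C; then i-Bu2AlH, −78 °C; aq. KNaC4H4O6 work-up
Reagents that add atoms: trimethylsilyl trifluoromethanesulfonate, C[Si](C)(C)OS(=O)(=O)C(F)(F)F
Why: In situ silylation turns the only enolisable ketone (C4) into its silyl enol ether and caps the C3 hydroxyl, so that hydride reduction touches only the C1 ketone (to the alcohol) and the lactone (to the lactol); the two new carbinol centres are removed in steps 10 and 12.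

Step 10
Reactants: 18 bis-silylated lactol alcohol
Product: 20 dihydroxy ketone with C18 methylene, via bis-silyl pyran 19 (not isolated)
Conditions: Et3SiH, BF3·OEt2, CH2Cl2, −78 → −40 °C; then 1 M HCl, THF, 0 °C
Reagents that add atoms: none
Why: Ionic hydrogenation of the lactol through the cyclic oxocarbenium ion keeps the O15–C18 bond and gives the C18 methylene, and the acidic work-up hydrolyses both silyl groups to restore the C4 ketone and the C3 hydroxyl.

Step 11
Reactants: 20 dihydroxy ketone
Product: 21 O-phenyl thiocarbonate at O1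
Conditions: PhOC(S)Cl, pyridine, DMAP (cat.), CH2Cl2, 25 °C
Reagents that add atoms: O-phenyl chlorothionoformate, S=C(Cl)Oc1ccccc1
Why: Thioacylation of the secondary C1 hydroxyl; the tertiary C3 hydroxyl is too hindered to react.

Step 12
Reactants: 21 thiocarbonate
Product: 22 tricyclic hydroxy ketone
Conditions: Bu3SnH, AIBN (cat.), toluene, 100 °C
Reagents that add atoms: none
Why: Barton–McCombie radical deoxygenation turns the temporary C1 oxygen function into the C1 methylene; only the irrelevant C1 carbinol centre is lost.

Step 13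
Reactants: 22 tricyclic hydroxy ketone
Product: 23 C5=C10 enone
Conditions: IBX, DMSO/toluene, 75 °C
Reagents that add atoms: none
Why: IBX dehydrogenation of the ketone can only give the C5=C10 enone because C3 and C11 are quaternary.

Step 14
Reactants: 23 enone
Product: 24 5-iodo enone
Conditions: I2, pyridine, CH2Cl2, 25 °C
Reagents that add atoms: iodine, II
Why: α-Iodination of the enone by conjugate addition of pyridine, iodination of the enolate and elimination.

Step 15
Reactants: 24 5-iodo enone; 25 tributyl(2-methylallyl)stannane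
Product: 26 5-(2-methylallyl) enone
Conditions: Pd2(dba)3 (cat.), AsPh3, CuI (cat.), NMP, 40 °C
Reagents that add atoms: 25 tributyl(2-methylallyl)stannane, CCCC[Sn](CCCC)(CCCC)CC(C)=C
Why: Stille cross-coupling of the α-iodoenone with the allylic stannane places the latent acetonyl group on C5.

Step 16
Reactants: 26 5-(2-methylallyl) enone; 27 vinylmagnesium bromide
Product: 29 trans-5-(2-methylallyl)-10-vinyl ketone, via silyl enol ether 28 (not isolated)
Conditions: CuBr·SMe2 (cat.), Me3SiCl, THF, −78 °C (3 equiv of 27); then 1 M HCl, THF, −20 °C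
Reagents that add atoms: 27 vinylmagnesium bromide, C=C[Mg]Br
Why: Copper-catalysed, chlorosilane-accelerated conjugate addition of the vinyl Grignard reagent should occur on the exo face of the seven-membered ring (away from the C12–C14 bridge of ring A) and set C10, and kinetic protonation of the silyl enol ether from the same exo face should then set C5 trans to the vinyl group.

Step 17
Reactants: 29 vinyl ketone
Product: 31 keto aldehyde with C5 acetonyl group, via bis-ozonide 30 (not isolated)
Conditions: O3, CH2Cl2, −78 °C; then PPh3, −78 → 25 °C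
Reagents that add atoms: ozone, [O-][O+]=O
Why: Ozonolysis with reductive work-up cleaves both terminal alkenes at once, turning the 2-methylallyl group into the acetonyl group and the vinyl group into the C9 aldehyde; no stereocentre is touched.

Step 18
Reactants: 31 keto aldehyde; 32 2-(dichloromethyl)-4,4,5,5-tetramethyl-1,3,2-dioxaborolane
Product: 33 (E)-alkenyl pinacol boronate
Conditions: CrCl2, lithium iodide, THF, 25 °C
Reagents that add atoms: 32 2-(dichloromethyl)-4,4,5,5-tetramethyl-1,3,2-dioxaborolane, ClC(Cl)B1OC(C)(C)C(C)(C)O1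
Why: Takai–Utimoto-type olefination with the geminal dichromium reagent is selective for the aldehyde over both ketones and should give the (E)-alkenylboronate by anti elimination from the more stable β-oxido intermediate.

Step 19
Reactants: 33 (E)-alkenyl pinacol boronate
Product: 34 potassium (E)-alkenyltrifluoroborate
Conditions: KHF2, MeOH/H2O, 25 °C
Reagents that add atoms: potassium hydrogen difluoride, [K+].[F-].F
Why: Exchange of the pinacol ligand for fluoride gives the trifluoroborate salt with retention of the alkene geometry.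

Step 20
Reactants: 34 potassium (E)-alkenyltrifluoroborate; 35 3-methylbut-2-enoic acid
Product: 36 target CNP0237201.1
Conditions: CuBr (cat.), DMAP, 4 Å molecular sieves, O2 (1 atm), CH2Cl2, 40 °C
Reagents that add atoms: 35 3-methylbut-2-enoic acid, CC(C)=CC(=O)O
Why: Chan–Lam-type oxidative copper-catalysed C–O coupling of the alkenyltrifluoroborate with the carboxylic acid should proceed with retention of the (E) geometry and leave the conjugated alkene of the acid in place.

**Compound list**

1 | (S)-(+)-carvone, (5S)-2-methyl-5-(prop-1-en-2-yl)cyclohex-2-en-1-one | CC1=CC[C@@H](CC1=O)C(C)=C | starting material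
2 | lithium (5S)-2-methyl-5-(prop-1-en-2-yl)cyclohex-1-en-1-olate | [Li+].[O-]C1=C(C)CC[C@@H](C1)C(C)=C | intermediate
3 | (2RS,5S)-2-methyl-5-(prop-1-en-2-yl)cyclohexan-1-one (dihydrocarvone, epimer mixture at C2) | CC1CC[C@@H](CC1=O)C(C)=C | intermediate
4 | (S)-1-phenylethylamine | C[C@H](N)c1ccccc1 | starting material
5 | (2RS,5S)-2-methyl-N-[(1S)-1-phenylethyl]-5-(prop-1-en-2-yl)cyclohexan-1-imine | CC1CC[C@@H](CC1=N[C@@H](C)c1ccccc1)C(C)=C | intermediate
6 | methyl acrylate | C=CC(=O)OC | starting material
7 | methyl 3-[(1R,4S)-1-methyl-2-{[(1S)-1-phenylethyl]imino}-4-(prop-1-en-2-yl)cyclohexyl]propanoate | COC(=O)CC[C@@]1(C)CC[C@@H](CC1=N[C@@H](C)c1ccccc1)C(C)=C | intermediate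
8 | methyl 3-[(1R,4S)-1-methyl-2-oxo-4-(prop-1-en-2-yl)cyclohexyl]propanoate | COC(=O)CC[C@@]1(C)CC[C@@H](CC1=O)C(C)=C | intermediate
9 | methyl 3-[(1R,4S)-4-(2-hydroxypropan-2-yl)-1-methyl-2-oxocyclohexyl]propanoate | COC(=O)CC[C@@]1(C)CC[C@@H](CC1=O)C(C)(C)O | intermediate
10 | lithium 3-[(1R,4S)-4-(2-hydroxypropan-2-yl)-1-methyl-2-oxocyclohexyl]propanoate | [Li+].[O-]C(=O)CC[C@@]1(C)CC[C@@H](CC1=O)C(C)(C)O | intermediate
11 | 3-[(1R,4S)-4-(2-hydroxypropan-2-yl)-1-methyl-2-oxocyclohexyl]propanoic acid | OC(=O)CC[C@@]1(C)CC[C@@H](CC1=O)C(C)(C)O | intermediate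
12 | methyl (triphenyl-λ5-phosphanylidene)acetate | COC(=O)C=P(c1ccccc1)(c1ccccc1)c1ccccc1 | starting material
13 | methyl 5-[(1R,4S)-4-(2-hydroxypropan-2-yl)-1-methyl-2-oxocyclohexyl]-3-oxo-2-(triphenyl-λ5-phosphanylidene)pentanoate | COC(=O)C(=P(c1ccccc1)(c1ccccc1)c1ccccc1)C(=O)CC[C@@]1(C)CC[C@@H](CC1=O)C(C)(C)O | intermediate
14 | methyl 5-[(1R,4S)-4-(2-hydroxypropan-2-yl)-1-methyl-2-oxocyclohexyl]-2,3-dioxopentanoate | COC(=O)C(=O)C(=O)CC[C@@]1(C)CC[C@@H](CC1=O)C(C)(C)O | intermediate
15 | bicyclo[4.3.1]decane aldol adduct: C2–C3 bond formed, C3 carrying OH and CO2Me (C18), C1 and C4 ketones, free C15–OH; C2, C3, C11, C14 arranged as in 36 | COC(=O)[C@@]1(O)C(=O)CC[C@@]2(C)CC[C@H](C(C)(C)O)[C@@H]1C2=O | intermediate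
16 | tricyclic keto lactone: C1 and C4 ketones, C3–OH, δ-lactone C18(=O)–O15; C2, C3, C11, C14 arranged as in 36 | C1C(=O)[C@]2(O)C(=O)OC(C)(C)[C@H]3CC[C@@](C)(C(=O)[C@@H]32)C1 | intermediate
17 | 16 as C3 trimethylsilyl ether and C4=C5 trimethylsilyl enol ether | C1=C(O[Si](C)(C)C)[C@]2(O[Si](C)(C)C)C(=O)OC(C)(C)[C@H]3CC[C@@](C)(C(=O)[C@@H]32)C1 | intermediate
18 | bis-silylated lactol alcohol: C1–OH and C18 lactol (epimer mixtures at C1 and C18) | C1=C(O[Si](C)(C)C)[C@]2(O[Si](C)(C)C)C(O)OC(C)(C)[C@H]3CC[C@@](C)(C(O)[C@@H]32)C1 | intermediate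
19 | bis-silylated pyran alcohol: C18 methylene, C1–OH (epimer mixture) | C1=C(O[Si](C)(C)C)[C@]2(O[Si](C)(C)C)COC(C)(C)[C@H]3CC[C@@](C)(C(O)[C@@H]32)C1 | intermediate
20 | dihydroxy ketone: C4 ketone, C3–OH, C1–OH (epimer mixture), pyran ring complete | C1C(=O)[C@]2(O)COC(C)(C)[C@H]3CC[C@@](C)(C(O)[C@@H]32)C1 | intermediate
21 | O-phenyl thiocarbonate of 20 at O1 | C1C(=O)[C@]2(O)COC(C)(C)[C@H]3CC[C@@](C)(C(OC(=S)Oc4ccccc4)[C@@H]32)C1 | intermediate
22 | tricyclic hydroxy ketone: C4 ketone, C3–OH, C1/C5/C10 methylene; C2, C3, C11, C14 as in 36 | C1C(=O)[C@]2(O)COC(C)(C)[C@H]3CC[C@@](C)(C[C@@H]32)C1 | intermediate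
23 | C5=C10 enone of 22 | C=1C(=O)[C@]2(O)COC(C)(C)[C@H]3CC[C@@](C)(C[C@@H]32)C=1 | intermediate
24 | 5-iodo enone | IC=1C(=O)[C@]2(O)COC(C)(C)[C@H]3CC[C@@](C)(C[C@@H]32)C=1 | intermediate
25 | tributyl(2-methylprop-2-en-1-yl)stannane | CCCC[Sn](CCCC)(CCCC)CC(C)=C | starting material
26 | 5-(2-methylprop-2-en-1-yl) enone | CC(=C)CC=1C(=O)[C@]2(O)COC(C)(C)[C@H]3CC[C@@](C)(C[C@@H]32)C=1 | intermediate
27 | vinylmagnesium bromide | C=C[Mg]Br | starting material
28 | C4 trimethylsilyl enol ether carrying the C10 vinyl group (C10 as in 36) | CC(=C)CC1=C(O[Si](C)(C)C)[C@]2(O)COC(C)(C)[C@H]3CC[C@@](C)(C[C@@H]32)[C@H]1C=C | intermediate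
29 | 5-(2-methylallyl)-10-vinyl ketone, C5 and C10 trans and arranged as in 36 | CC(=C)C[C@@H]1C(=O)[C@]2(O)COC(C)(C)[C@H]3CC[C@@](C)(C[C@@H]32)[C@H]1C=C | intermediate
30 | bis-ozonide (1,2,4-trioxolanes from both alkenes of 29, epimer mixture at the trioxolane carbons) | CC1(OCOO1)C[C@@H]1C(=O)[C@]2(O)COC(C)(C)[C@H]3CC[C@@](C)(C[C@@H]32)[C@H]1C1OCOO1 | intermediate
31 | keto aldehyde: C5 acetonyl, C10 formyl (C9) | CC(=O)C[C@@H]1C(=O)[C@]2(O)COC(C)(C)[C@H]3CC[C@@](C)(C[C@@H]32)[C@H]1C=O | intermediate
32 | 2-(dichloromethyl)-4,4,5,5-tetramethyl-1,3,2-dioxaborolane | ClC(Cl)B1OC(C)(C)C(C)(C)O1 | starting material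
33 | (E)-alkenyl pinacol boronate (C9=C8–B) | CC(=O)C[C@@H]1C(=O)[C@]2(O)COC(C)(C)[C@H]3CC[C@@](C)(C[C@@H]32)[C@H]1/C=C/B1OC(C)(C)C(C)(C)O1 | intermediate
34 | potassium (E)-alkenyltrifluoroborate | CC(=O)C[C@@H]1C(=O)[C@]2(O)COC(C)(C)[C@H]3CC[C@@](C)(C[C@@H]32)[C@H]1/C=C/[B-](F)(F)F.[K+] | intermediate
35 | 3-methylbut-2-enoic acid | CC(C)=CC(=O)O | starting material
36 | CNP0237201.1: (E)-enol 3-methylbut-2-enoate at C8, C5 acetonyl, C4 ketone, C3–OH; (2S,3R,5S,10S,11S,14S) in the locants above | CC(=O)C[C@@H]1C(=O)[C@]2(O)COC(C)(C)[C@H]3CC[C@@](C)(C[C@@H]32)[C@H]1/C=C/OC(=O)C=C(C)C | target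

**Step count and risks**

Total step count: 20. Longest linear sequence: 20 steps (1 → 36); every other input is a commercial reagent.

Steps most likely to fail:

1. Step 8. The cascade may stall at the kinetically easier six-membered aldol closure onto C4, or the lactonisation may lag because ring A has to leave its chair, so that the reversible adducts revert on work-up. Fallback, stepwise ring expansion with known chemistry: setting out from 14, the aldol is run under kinetic control (MgBr2·OEt2, i-Pr2NEt, −40 °C) to give on purpose the bridged C4 aldol regioisomer F1, in which C2 is bonded to C4. F1 is isolated and submitted to a separate Lewis-acid-promoted α-ketol rearrangement (Al(O-t-Bu)3, toluene, 80 °C). C2 should migrate with retention from C4 to the keto ester carbonyl C3, driven by the change of a vicinal dicarbonyl into a 1,3-dicarbonyl, and the ring-expanded hydroxy ester should lactonise under the same conditions. The sequence comes back to the route at 16.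

2. Step 16. The protonation at C5 may show poor facial selectivity or equilibrate toward the cis-5,10 isomer. Fallback with the C5 hydrogen delivered irreversibly by a radical: setting out from 23, copper-catalysed addition of vinylmagnesium bromide (CuBr·SMe2 cat., THF, −78 °C, aq. NH4Cl) gives the C10-vinyl ketone F4. α-Methylenation (paraformaldehyde, N-methylanilinium trifluoroacetate, THF, reflux) gives the C5-methylene ketone F5. Conjugate addition of the acetyl radical (Se-phenyl selenoacetate, Bu3SnH, AIBN, benzene, 80 °C) then forms the C6–C7 bond, and the α-keto radical at C5 takes its hydrogen from the stannane on the exo face, giving the C5-acetonyl C10-vinyl ketone F6. Ozonolysis of the vinyl group (O3; PPh3) comes back to the route at 31.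

3. Step 9. Incomplete in situ silylation or over-reduction of the lactol would destroy the chemoselectivity between the C4 ketone and the two carbonyl groups that are to be reduced. Fallback without protection: setting out from 16, all three carbonyl groups are reduced (i-Bu2AlH, CH2Cl2, −78 °C) to the lactol triol F2. The lactol is deoxygenated (Et3SiH, BF3·OEt2, −78 °C) to the pyran triol F3. The secondary hydroxyl of the 3,4-diol is then re-oxidised chemoselectively by tin-mediated diol oxidation (Me2SnCl2 cat., K2CO3, 1,3-dibromo-5,5-dimethylhydantoin, CH2Cl2/H2O), which should spare the isolated C1 alcohol. This comes back to the route at 20.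

**Further compounds**

F1 | step 8 | bridged C4 aldol regioisomer: 9-oxobicyclo[3.3.1]nonane with C2 bonded to C4, C4 carrying OH and the C3(=O)–C18O2Me keto ester, free C15–OH (C4 configuration not defined) | COC(=O)C(=O)C1(O)CC[C@@]2(C)CC[C@H](C(C)(C)O)[C@@H]1C2=O
F2 | step 9 | lactol triol: C1–OH, C3–OH, C4–OH, C18 lactol (epimer mixtures at C1, C4, C18) | C1C(O)[C@]2(O)C(O)OC(C)(C)[C@H]3CC[C@@](C)(C(O)[C@@H]32)C1
F3 | step 9 | pyran triol: C1–OH, C3–OH, C4–OH, C18 methylene (epimer mixtures at C1, C4) | C1C(O)[C@]2(O)COC(C)(C)[C@H]3CC[C@@](C)(C(O)[C@@H]32)C1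
F4 | step 16 | C10-vinyl ketone with C5 methylene (C10 as in 36) | C1C(=O)[C@]2(O)COC(C)(C)[C@H]3CC[C@@](C)(C[C@@H]32)[C@H]1C=C
F5 | step 16 | C5-methylene (exocyclic enone) C10-vinyl ketone | C=C1C(=O)[C@]2(O)COC(C)(C)[C@H]3CC[C@@](C)(C[C@@H]32)[C@H]1C=C
F6 | step 16 | C5-acetonyl C10-vinyl ketone (C5 and C10 as in 36) | CC(=O)C[C@@H]1C(=O)[C@]2(O)COC(C)(C)[C@H]3CC[C@@](C)(C[C@@H]32)[C@H]1C=C
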